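Rings: A = terminal 3,5-dihydroxyphenoxy ring. B = next ring (C1–O–A, C4–O–C, C5–B′). C = 2,6-dihydroxy-1,4-dioxy ring (C1–O–B, C4–O–D). D = tris(aryloxy) ring (C1–O–C, C2–O–E, C6–O–F, C4–OH). E, F = arms (C1–O–D, C5–E′ or F′). Primed rings are C-linked 2,4,6-trihydroxyphenyl groups.
Cuts, in retrosynthetic order: the 22 O–H groups (carried as O–Me); the ether D-C1–O–C-C4; the two biaryl bonds E-C5–E′-C1 and F-C5–F′-C1 together; then D-C2–O and D-C6–O. In the left half the cuts are A-C1–O, B-C4–O and B-C5–B′-C1.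
Enabling feature: in each 4-hydroxy-2,6-dimethoxyphenoxy arm the free hydroxyl on C4 is flanked by two equivalent open carbons (C3, C5), and C1, para to it, is blocked by O–D. 1,3,5-Trimethoxybenzene has three equivalent C–H carbons, so oxidising the two phenols can join E-C5 to E′-C1 and F-C5 to F′-C1 in only one regiochemical sense, without halide or boron.
Forward logic: no ring is built; all nine are bought. Every aryl ether is made with the crowded 2,6-dioxygenated phenol as nucleophile. Fluorobenzaldehydes are the electrophiles, and each formyl group is then turned into the next phenol by Baeyer–Villiger oxidation.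
Order: right half, D + two arm rings → bisphenol → twofold anodic arylation (E′, F′) → ring D phenol. Left half, B + B′ (Suzuki–Miyaura), + C (fluoride substitution), + A (CuI). The halves are joined at D-C1–O–C-C4 and all methyl ethers are cleaved last.
Stereochemistry: the target has no stereocentre, and each of the three biaryl axes carries a ring that is symmetric about the axis, so nothing stereochemical has to be set.

Key step: step 5

Assumption: 1, 2, 10, 16, 18 and 23 are taken as catalogue compounds; of these, the availability of 16 is the least certain.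

Step 1
Reactants: 1 2,6-difluoro-4-methoxybenzaldehyde (ring D); 2 4-bromo-2,6-dimethoxyphenol (2.3 equiv, rings E and F)
Product: 4 2,6-bis(4-bromo-2,6-dimethoxyphenoxy)-4-methoxybenzaldehyde, via mono-ether fluoroaldehyde 3 (not isolated)
Conditions: Cs2CO3, DMSO, 110 °C
Reagents that add atoms: none
Why: Twofold nucleophilic aromatic substitution, in which both fluorides are ortho to the formyl group, the 4-methoxy group and the first aryloxy group are meta to the carbon attacked and so leave the Meisenheimer charge undisturbed, and the aryl bromides of 2 are inert without a metal.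

Step 2
Reactants: 4 2,6-bis(4-bromo-2,6-dimethoxyphenoxy)-4-methoxybenzaldehyde
Product: 6 2,6-bis(4-bromo-2,6-dimethoxyphenoxy)-4-methoxyphenol, via aryl formate 5 (not isolated)
Conditions: mCPBA, CH2Cl2, 0 °C to rt; aq Na2SO3 wash; then K2CO3 (cat.), MeOH, rt
Reagents that add atoms: mCPBA (3-chloroperoxybenzoic acid), O=C(OO)c1cccc(Cl)c1
Why: Baeyer–Villiger oxidation of a 2,4,6-trioxygenated benzaldehyde, where the electron-rich aryl group migrates in preference to hydrogen, followed by methanolysis of the formate only after the excess peracid has been destroyed.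

Step 3
Reactants: 6 2,6-bis(4-bromo-2,6-dimethoxyphenoxy)-4-methoxyphenol
Product: 7 2-(benzyloxy)-1,3-bis(4-bromo-2,6-dimethoxyphenoxy)-5-methoxybenzene
Conditions: BnBr, K2CO3, DMF, 60 °C
Reagents that add atoms: benzyl bromide, BrCc1ccccc1
Why: Williamson etherification with a reactive, unhindered halide masks the easily oxidised ring D hydroxyl so that only the arm phenols are free in step 5.

Step 4
Reactants: 7 2-(benzyloxy)-1,3-bis(4-bromo-2,6-dimethoxyphenoxy)-5-methoxybenzene
Product: 9 4,4′-{[2-(benzyloxy)-5-methoxy-1,3-phenylene]bis(oxy)}bis(3,5-dimethoxyphenol), via monohydroxylated bromide 8 (not isolated)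
Conditions: Pd2(dba)3 (2 mol %), tBuXPhos (8 mol %), KOH, 1,4-dioxane/H2O, 100 °C, argon; then aq HCl
Reagents that add atoms: potassium hydroxide, [K+].[OH-]
Why: Palladium-catalysed hydroxylation of aryl bromides, in which zerovalent palladium bearing the bulky biaryl phosphine inserts into each unhindered C–Br bond and the arylpalladium hydroxide eliminates the phenoxide; benzyl, methyl and diaryl ethers are inert to hot aqueous KOH.

Step 5
Reactants: 9 4,4′-{[2-(benzyloxy)-5-methoxy-1,3-phenylene]bis(oxy)}bis(3,5-dimethoxyphenol); 10 1,3,5-trimethoxybenzene (6 equiv, two enter)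
Product: 12 4,4′-{[2-(benzyloxy)-5-methoxy-1,3-phenylene]bis(oxy)}bis[3,5-dimethoxy-2-(2,4,6-trimethoxyphenyl)phenol], via mono-biaryl bisphenol 11 (not isolated)
Conditions: boron-doped diamond anode, Pt cathode, undivided cell, constant current (5 mA cm−2, about 4.4 F per mol of 9), Bu3MeN(O3SOMe) (0.1 M), dry 1,1,1,3,3,3-hexafluoropropan-2-ol, 50 °C
Reagents that add atoms: none
Why: The two free phenols (E-C4–OH, F-C4–OH), hydrogen-bonded to the fluorinated alcohol, are the groups of lowest oxidation potential and each loses an electron and a proton at the anode to give a phenoxyl radical with spin density on its open ortho carbons. The excess arene 10 adds through one of its three equivalent C–H carbons to E-C5 and then to F-C5, and loss of a second electron and of two protons restores both aromatic rings while protons are reduced to hydrogen at the cathode; the closest known reaction type is the anodic dehydrogenative phenol–arene cross-coupling at boron-doped diamond in fluorinated alcohols. No ring closes and no stereocentre forms, because each new axis carries a ring that is symmetric about it. Chemoselectivity for the arms over ring D and over 10 rests on the free hydroxyls, since ring D is fully etherified and 10 is harder to oxidise than a trioxygenated phenol, and regiochemistry is fixed because C3 and C5 of each arm are equivalent and C1 is blocked by O–D. A single arylation per arm rests on the excess of 10, on stopping at about two faradays per bond and on the twisted new aryl group, which shields the phenol it flanks. The solvent is kept free of water and methanol so that no oxygen nucleophile can add to C1 of an over-oxidised arm and expel ring D.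

Step 6
Reactants: 12 bis-biaryl bisphenol
Product: 14 2-(benzyloxy)-5-methoxy-1,3-bis[2,4,6-trimethoxy-3-(2,4,6-trimethoxyphenyl)phenoxy]benzene, via monomethyl ether 13 (not isolated)
Conditions: MeI, K2CO3, DMF, 40 °C
Reagents that add atoms: iodomethane, CI
Why: Williamson methylation with a small electrophile caps both phenols next to the new aryl groups, so that the ring D hydroxyl is the only free one at the coupling of the halves.

Step 7
Reactants: 14 2-(benzyloxy)-5-methoxy-1,3-bis[2,4,6-trimethoxy-3-(2,4,6-trimethoxyphenyl)phenoxy]benzene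
Product: 15 4-methoxy-2,6-bis[2,4,6-trimethoxy-3-(2,4,6-trimethoxyphenyl)phenoxy]phenol
Conditions: H2 (1 atm), Pd/C (10 wt %), EtOAc/MeOH, rt
Reagents that add atoms: none
Why: Catalytic hydrogenolysis cleaves the benzyl–oxygen bond alone, since the molecule holds no halogen or alkene at this stage and methyl and diaryl ethers are inert.

Step 8
Reactants: 16 4-fluoro-2,6-dimethoxybenzaldehyde (ring B)
Product: 17 3-bromo-4-fluoro-2,6-dimethoxybenzaldehyde
Conditions: NBS (1.0 equiv), MeCN, 0 °C to rt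
Reagents that add atoms: N-bromosuccinimide, O=C1CCC(=O)N1Br
Why: Electrophilic aromatic bromination at one of the two equivalent carbons C3/C5, each ortho and para to a methoxy group and meta to the formyl group, with the first bromine slowing a second substitution.

Step 9
Reactants: 17 3-bromo-4-fluoro-2,6-dimethoxybenzaldehyde; 18 2,4,6-trimethoxyphenylboronic acid (2 equiv, ring B′)
Product: 19 4-fluoro-2,6-dimethoxy-3-(2,4,6-trimethoxyphenyl)benzaldehyde
Conditions: Pd(OAc)2 (5 mol %), SPhos (10 mol %), K3PO4, toluene/H2O 10:1, 100 °C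
Reagents that add atoms: none
Why: Suzuki–Miyaura coupling with a dialkylbiarylphosphine, the ligand class established for biaryls with four ortho substituents; one of those substituents here is only fluorine, the C–F bond is inert to palladium, and the excess of 18 offsets its protodeboronation.

Step 10
Reactants: 19 4-fluoro-2,6-dimethoxy-3-(2,4,6-trimethoxyphenyl)benzaldehyde; 2 4-bromo-2,6-dimethoxyphenol (1.3 equiv, ring C)
Product: 20 4-(4-bromo-2,6-dimethoxyphenoxy)-2,6-dimethoxy-3-(2,4,6-trimethoxyphenyl)benzaldehyde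
Conditions: Cs2CO3, DMSO, 120 °C
Reagents that add atoms: none
Why: Nucleophilic aromatic substitution of the small fluoride para to the formyl group, with both methoxy groups meta to the reacting carbon, makes the crowded ether C-C1–O–B-C4 without a metal, so the bromide of ring C stays untouched.

Step 11
Reactants: 20 4-(4-bromo-2,6-dimethoxyphenoxy)-2,6-dimethoxy-3-(2,4,6-trimethoxyphenyl)benzaldehyde
Product: 22 4-(4-bromo-2,6-dimethoxyphenoxy)-2,6-dimethoxy-3-(2,4,6-trimethoxyphenyl)phenol, via aryl formate 21 (not isolated)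
Conditions: mCPBA (1.1 equiv), CH2Cl2, 0 °C; aq Na2SO3 wash; then K2CO3 (cat.), MeOH, rt
Reagents that add atoms: mCPBA (3-chloroperoxybenzoic acid), O=C(OO)c1cccc(Cl)c1
Why: Baeyer–Villiger oxidation of a 2,4,6-trioxygenated benzaldehyde is fast at 0 °C, so close to one equivalent of peracid should be consumed at the formyl group before it attacks ring B′, and methanolysis then frees the B-C1 hydroxyl.

Step 12
Reactants: 22 4-(4-bromo-2,6-dimethoxyphenoxy)-2,6-dimethoxy-3-(2,4,6-trimethoxyphenyl)phenol; 23 1-iodo-3,5-dimethoxybenzene (3 equiv, ring A)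
Product: 24 5-bromo-2-[4-(3,5-dimethoxyphenoxy)-3,5-dimethoxy-2-(2,4,6-trimethoxyphenyl)phenoxy]-1,3-dimethoxybenzene
Conditions: CuI (10 mol %), picolinic acid (20 mol %), K3PO4, DMSO, 80 °C, argon
Reagents that add atoms: none
Why: Ullmann-type diaryl ether synthesis between a 2,6-dimethoxyphenoxide and an unhindered aryl iodide, in which the faster reaction of C–I than of C–Br with monovalent copper, together with the excess of 23, should keep the ring C bromide in place.

Step 13
Reactants: 15 4-methoxy-2,6-bis[2,4,6-trimethoxy-3-(2,4,6-trimethoxyphenyl)phenoxy]phenol; 24 bromo A–B(B′)–C fragment (1.3 equiv)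
Product: 25 docosa-O-methyl ether of the target
Conditions: CuI (0.3 equiv), picolinic acid (0.6 equiv), K3PO4, DMSO, 110 °C, argon
Reagents that add atoms: none
Why: Ullmann-type coupling in its favourable polarity, with the doubly flanked ring D phenoxide as nucleophile and C-C4–Br, which has two ortho hydrogens, as electrophile; picolinic acid and CuI are a combination established for ortho,ortho′-disubstituted phenols, and no other halide or free hydroxyl is present.

Step 14
Reactants: 25 docosa-O-methyl ether of the target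
Product: 26 CNP0117322.0
Conditions: BBr3 (excess), CH2Cl2, −78 °C to rt, argon; then H2O
Reagents that add atoms: none
Why: Lewis-acid cleavage of aryl methyl ethers, in which bromide attacks only the methyl carbon of each boron-complexed ether, so diaryl ether and biaryl bonds persist and hydrolysis frees all 22 hydroxyl groups.

Compound list
1 | 2,6-difluoro-4-methoxybenzaldehyde | COc1cc(F)c(C=O)c(F)c1 | starting material
2 | 4-bromo-2,6-dimethoxyphenol | COc1cc(Br)cc(OC)c1O | starting material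
3 | 2-(4-bromo-2,6-dimethoxyphenoxy)-6-fluoro-4-methoxybenzaldehyde | COc1cc(F)c(C=O)c(Oc2c(OC)cc(Br)cc2OC)c1 | intermediate
4 | 2,6-bis(4-bromo-2,6-dimethoxyphenoxy)-4-methoxybenzaldehyde | COc1cc(Oc2c(OC)cc(Br)cc2OC)c(C=O)c(Oc2c(OC)cc(Br)cc2OC)c1 | intermediate
5 | 2,6-bis(4-bromo-2,6-dimethoxyphenoxy)-4-methoxyphenyl formate | COc1cc(Oc2c(OC)cc(Br)cc2OC)c(OC=O)c(Oc2c(OC)cc(Br)cc2OC)c1 | intermediate
6 | 2,6-bis(4-bromo-2,6-dimethoxyphenoxy)-4-methoxyphenol | COc1cc(Oc2c(OC)cc(Br)cc2OC)c(O)c(Oc2c(OC)cc(Br)cc2OC)c1 | intermediate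
7 | 2-(benzyloxy)-1,3-bis(4-bromo-2,6-dimethoxyphenoxy)-5-methoxybenzene | COc1cc(Oc2c(OC)cc(Br)cc2OC)c(OCc2ccccc2)c(Oc2c(OC)cc(Br)cc2OC)c1 | intermediate
8 | 4-[2-(benzyloxy)-3-(4-bromo-2,6-dimethoxyphenoxy)-5-methoxyphenoxy]-3,5-dimethoxyphenol | COc1cc(Oc2c(OC)cc(O)cc2OC)c(OCc2ccccc2)c(Oc2c(OC)cc(Br)cc2OC)c1 | intermediate
9 | 4,4′-{[2-(benzyloxy)-5-methoxy-1,3-phenylene]bis(oxy)}bis(3,5-dimethoxyphenol), the D(E)(F) bisphenol | COc1cc(Oc2c(OC)cc(O)cc2OC)c(OCc2ccccc2)c(Oc2c(OC)cc(O)cc2OC)c1 | intermediate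
10 | 1,3,5-trimethoxybenzene | COc1cc(OC)cc(OC)c1 | starting material
11 | bisphenol 9 carrying a 2,4,6-trimethoxyphenyl group at E-C5 only | COc1cc(Oc2c(OC)cc(O)c(-c3c(OC)cc(OC)cc3OC)c2OC)c(OCc2ccccc2)c(Oc2c(OC)cc(O)cc2OC)c1 | intermediate
12 | 4,4′-{[2-(benzyloxy)-5-methoxy-1,3-phenylene]bis(oxy)}bis[3,5-dimethoxy-2-(2,4,6-trimethoxyphenyl)phenol], the D(E–E′)(F–F′) bisphenol | COc1cc(Oc2c(OC)cc(O)c(-c3c(OC)cc(OC)cc3OC)c2OC)c(OCc2ccccc2)c(Oc2c(OC)cc(O)c(-c3c(OC)cc(OC)cc3OC)c2OC)c1 | intermediate
13 | monomethyl ether of 12 (E-C4–OMe, F-C4–OH) | COc1cc(Oc2c(OC)cc(OC)c(-c3c(OC)cc(OC)cc3OC)c2OC)c(OCc2ccccc2)c(Oc2c(OC)cc(O)c(-c3c(OC)cc(OC)cc3OC)c2OC)c1 | intermediate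
14 | 2-(benzyloxy)-5-methoxy-1,3-bis[2,4,6-trimethoxy-3-(2,4,6-trimethoxyphenyl)phenoxy]benzene | COc1cc(Oc2c(OC)cc(OC)c(-c3c(OC)cc(OC)cc3OC)c2OC)c(OCc2ccccc2)c(Oc2c(OC)cc(OC)c(-c3c(OC)cc(OC)cc3OC)c2OC)c1 | intermediate
15 | 4-methoxy-2,6-bis[2,4,6-trimethoxy-3-(2,4,6-trimethoxyphenyl)phenoxy]phenol | COc1cc(Oc2c(OC)cc(OC)c(-c3c(OC)cc(OC)cc3OC)c2OC)c(O)c(Oc2c(OC)cc(OC)c(-c3c(OC)cc(OC)cc3OC)c2OC)c1 | intermediate
16 | 4-fluoro-2,6-dimethoxybenzaldehyde | COc1cc(F)cc(OC)c1C=O | starting material
17 | 3-bromo-4-fluoro-2,6-dimethoxybenzaldehyde | COc1cc(F)c(Br)c(OC)c1C=O | intermediate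
18 | 2,4,6-trimethoxyphenylboronic acid | COc1cc(OC)c(B(O)O)c(OC)c1 | starting material
19 | 4-fluoro-2,6-dimethoxy-3-(2,4,6-trimethoxyphenyl)benzaldehyde | COc1cc(F)c(-c2c(OC)cc(OC)cc2OC)c(OC)c1C=O | intermediate
20 | 4-(4-bromo-2,6-dimethoxyphenoxy)-2,6-dimethoxy-3-(2,4,6-trimethoxyphenyl)benzaldehyde | COc1cc(Oc2c(OC)cc(Br)cc2OC)c(-c2c(OC)cc(OC)cc2OC)c(OC)c1C=O | intermediate
21 | 4-(4-bromo-2,6-dimethoxyphenoxy)-2,6-dimethoxy-3-(2,4,6-trimethoxyphenyl)phenyl formate | COc1cc(Oc2c(OC)cc(Br)cc2OC)c(-c2c(OC)cc(OC)cc2OC)c(OC)c1OC=O | intermediate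
22 | 4-(4-bromo-2,6-dimethoxyphenoxy)-2,6-dimethoxy-3-(2,4,6-trimethoxyphenyl)phenol | COc1cc(Oc2c(OC)cc(Br)cc2OC)c(-c2c(OC)cc(OC)cc2OC)c(OC)c1O | intermediate
23 | 1-iodo-3,5-dimethoxybenzene | COc1cc(I)cc(OC)c1 | starting material
24 | 5-bromo-2-[4-(3,5-dimethoxyphenoxy)-3,5-dimethoxy-2-(2,4,6-trimethoxyphenyl)phenoxy]-1,3-dimethoxybenzene, the bromo A–B(B′)–C fragment | COc1cc(OC)cc(Oc2c(OC)cc(Oc3c(OC)cc(Br)cc3OC)c(-c3c(OC)cc(OC)cc3OC)c2OC)c1 | intermediate
25 | docosa-O-methyl ether of the target | COc1cc(OC)cc(Oc2c(OC)cc(Oc3c(OC)cc(Oc4c(Oc5c(OC)cc(OC)c(-c6c(OC)cc(OC)cc6OC)c5OC)cc(OC)cc4Oc4c(OC)cc(OC)c(-c5c(OC)cc(OC)cc5OC)c4OC)cc3OC)c(-c3c(OC)cc(OC)cc3OC)c2OC)c1 | intermediate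
26 | CNP0117322.0 | Oc1cc(O)cc(Oc2c(O)cc(Oc3c(O)cc(Oc4c(Oc5c(O)cc(O)c(-c6c(O)cc(O)cc6O)c5O)cc(O)cc4Oc4c(O)cc(O)c(-c5c(O)cc(O)cc5O)c4O)cc3O)c(-c3c(O)cc(O)cc3O)c2O)c1 | target

Total step count: 14. Longest linear sequence: 9 steps (steps 1 to 7, 13 and 14). The left half (steps 8 to 12) is made in parallel.

Steps most likely to fail

Step 5. The para-aryloxyphenol arms may be oxidised beyond the radical stage, with attack at C1 and loss of ring D. The second coupling may stall after the first. A further arylation at the remaining ortho carbon (E-C3, F-C3) or homocoupling of the arms may compete.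
The fallback sets out from 9 and comes back at 14. It replaces C–H/C–H coupling by halogenation and cross-coupling:
- NBS (2 equiv, MeCN, 0 °C) brominates each arm ortho to its hydroxyl to give the dibromo bisphenol F1.
- MeI and K2CO3 give the dibromo dimethyl ether F2.
- A twofold Suzuki–Miyaura coupling of F2 with 18 (Pd(OAc)2, SPhos, K3PO4, toluene, 110 °C) gives 14.

Step 13. The phenoxide of 15 lies between two very large aryloxy groups. Binding to copper and C–O bond formation may therefore be slower than hydrodebromination of 24 and than oxidative degradation of the electron-rich phenol.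
The fallback sets out from 15 and comes back at 25. It grows the chain one ring at a time by substitution of small activated fluorides instead of coupling two large halves:
- The phenoxide of 15 displaces the fluoride of 16 (Cs2CO3, DMSO) to give the D–O–C aldehyde F3.
- mCPBA gives the ring C formate F4, and methanolysis gives the ring C phenol F5.
- F5 displaces the fluoride of 19 to give the C–O–B(B′) aldehyde F6.
- A second Baeyer–Villiger oxidation gives the ring B formate F7, and methanolysis gives the ring B phenol F8.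
- Coupling of F8 with iodide 23 (CuI, picolinic acid, K3PO4) gives 25.

Step 10. Addition of the hindered phenoxide next to the twisted trimethoxyphenyl group may be too slow. Forcing temperatures may then bring on demethylation or loss of the formyl group.
The fallback sets out from 16 and comes back at 20. It inverts the order, so that the ether is made beside a flat iodine substituent and the biaryl bond follows:
- NIS with catalytic CF3CO2H in MeCN gives the iodo fluoroaldehyde F9.
- Phenol 2 displaces its fluoride (Cs2CO3, DMSO) to give the iodo bromo diaryl ether F10.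
- A Suzuki–Miyaura coupling with 18 at moderate temperature (Pd(PPh3)4, K3PO4, DMF, 70 °C) uses the faster oxidative addition of C–I than of C–Br to give 20.

Further compounds
F1 | step 5 | 4,4′-{[2-(benzyloxy)-5-methoxy-1,3-phenylene]bis(oxy)}bis(2-bromo-3,5-dimethoxyphenol) | COc1cc(Oc2c(OC)cc(O)c(Br)c2OC)c(OCc2ccccc2)c(Oc2c(OC)cc(O)c(Br)c2OC)c1
F2 | step 5 | 2-(benzyloxy)-1,3-bis(3-bromo-2,4,6-trimethoxyphenoxy)-5-methoxybenzene | COc1cc(Oc2c(OC)cc(OC)c(Br)c2OC)c(OCc2ccccc2)c(Oc2c(OC)cc(OC)c(Br)c2OC)c1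
F3 | step 13 | 4-{4-methoxy-2,6-bis[2,4,6-trimethoxy-3-(2,4,6-trimethoxyphenyl)phenoxy]phenoxy}-2,6-dimethoxybenzaldehyde | COc1cc(Oc2c(OC)cc(OC)c(-c3c(OC)cc(OC)cc3OC)c2OC)c(Oc2cc(OC)c(C=O)c(OC)c2)c(Oc2c(OC)cc(OC)c(-c3c(OC)cc(OC)cc3OC)c2OC)c1
F4 | step 13 | formate of the ring C phenol (F3 with OCHO in place of CHO) | COc1cc(Oc2c(OC)cc(OC)c(-c3c(OC)cc(OC)cc3OC)c2OC)c(Oc2cc(OC)c(OC=O)c(OC)c2)c(Oc2c(OC)cc(OC)c(-c3c(OC)cc(OC)cc3OC)c2OC)c1
F5 | step 13 | 4-{4-methoxy-2,6-bis[2,4,6-trimethoxy-3-(2,4,6-trimethoxyphenyl)phenoxy]phenoxy}-2,6-dimethoxyphenol | COc1cc(Oc2c(OC)cc(OC)c(-c3c(OC)cc(OC)cc3OC)c2OC)c(Oc2cc(OC)c(O)c(OC)c2)c(Oc2c(OC)cc(OC)c(-c3c(OC)cc(OC)cc3OC)c2OC)c1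
F6 | step 13 | aldehyde in which the hydroxyl of F5 carries the 4-formyl-3,5-dimethoxy-2-(2,4,6-trimethoxyphenyl)phenyl group (ring B with B′) | COc1cc(Oc2c(OC)cc(OC)c(-c3c(OC)cc(OC)cc3OC)c2OC)c(Oc2cc(OC)c(Oc3cc(OC)c(C=O)c(OC)c3-c3c(OC)cc(OC)cc3OC)c(OC)c2)c(Oc2c(OC)cc(OC)c(-c3c(OC)cc(OC)cc3OC)c2OC)c1
F7 | step 13 | formate of the ring B phenol (F6 with OCHO in place of CHO) | COc1cc(Oc2c(OC)cc(OC)c(-c3c(OC)cc(OC)cc3OC)c2OC)c(Oc2cc(OC)c(Oc3cc(OC)c(OC=O)c(OC)c3-c3c(OC)cc(OC)cc3OC)c(OC)c2)c(Oc2c(OC)cc(OC)c(-c3c(OC)cc(OC)cc3OC)c2OC)c1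
F8 | step 13 | ring B phenol (25 lacking ring A, B-C1–OH free) | COc1cc(Oc2c(OC)cc(OC)c(-c3c(OC)cc(OC)cc3OC)c2OC)c(Oc2cc(OC)c(Oc3cc(OC)c(O)c(OC)c3-c3c(OC)cc(OC)cc3OC)c(OC)c2)c(Oc2c(OC)cc(OC)c(-c3c(OC)cc(OC)cc3OC)c2OC)c1
F9 | step 10 | 4-fluoro-3-iodo-2,6-dimethoxybenzaldehyde | COc1cc(F)c(I)c(OC)c1C=O
F10 | step 10 | 4-(4-bromo-2,6-dimethoxyphenoxy)-3-iodo-2,6-dimethoxybenzaldehyde | COc1cc(Oc2c(OC)cc(Br)cc2OC)c(I)c(OC)c1C=O
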